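**Retrosynthetic overview**

1. Feature: ring A'' of the flavone half (C4a''–C5''–C6''–C7''–C8''–C8a'') is a phloroglucinol whose C8'' carries C6 of flavanone ring A. The two oxygens beside C8'' have different fates (C8a''–O becomes pyranone O1'', C7''–O stays a phenol), and four oxygens flank the C6–C8'' axis, so a late biaryl coupling is unattractive.
2. Key disconnection: ring A'' is cut into the alkyne C8''≡C7'' of an aryl siloxyalkyne (ring A already on C8'') and the four-carbon vinylketene C8a''=C6''–C5''=C4a'', released by light from an α-siloxyvinyl diazoketone. The axis thus begins as an aryl–alkyne bond and C8a''–OH emerges as the only free hydroxyl.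
3. Flavone ring C'': O1''–C2'' by oxa-Michael addition of that hydroxyl to an aryl propiolate, C4''–C4a'' by acylative closure. Flavanone ring C: O1–C2 by Mitsunobu inversion of an (R)-β-hydroxy ester at the oxygen para to the axis, C4–C4a by acylative closure.
4. Ring order: A (bought) → A'' (step 7) → C'' (step 12) → C (step 19); rings B'' and B are bought.
5. Protecting groups: allyl on the para oxygen (outlasts the acidic closure, leaves under neutral palladium catalysis). A silyl enol ether for C5''–O (clean O-functionalisation of butanedione). A benzyl carbonate on 4'-O (keeps benzylic C2 from ionising). Benzyl elsewhere, for one final hydrogenolysis.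

Key step: step 7

Assumption: the SMILES fixes only C2 (S) and gives no descriptor for the hindered C6–C8'' axis, so both orientations about it count as the target. The axis becomes stereogenic only in step 19 and is not controlled there.

**Route**

Step 1
Reactants: 1 2,4,6-trihydroxybenzaldehyde
Product: 2 4-(allyloxy)-2,6-dihydroxybenzaldehyde
Conditions: allyl alcohol (1.0 equiv), PPh3, DIAD, THF, 0 °C → rt
Reagents that add atoms: allyl alcohol, C=CCO
Why: Mitsunobu etherification should pick the 4-OH, the most acidic hydroxyl and the one not tied to the formyl group by hydrogen bonding, and O-alkylation through the alkoxyphosphonium salt avoids the C-allylation that phloroglucinol anions show with allyl halides.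

Step 2
Reactants: 2 4-(allyloxy)-2,6-dihydroxybenzaldehyde
Product: 3 4-(allyloxy)-2,6-bis(benzyloxy)benzaldehyde
Conditions: BnBr (2.5 equiv), K2CO3, DMF, 60 °C
Reagents that add atoms: benzyl bromide, BrCc1ccccc1
Why: Williamson etherification with excess halide and gentle heating should alkylate both chelated ortho hydroxyls, while aldehyde and allyl ether are inert to carbonate.

Step 3
Reactants: 3 4-(allyloxy)-2,6-bis(benzyloxy)benzaldehyde
Product: 4 5-(allyloxy)-1,3-bis(benzyloxy)-2-ethynylbenzene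
Conditions: dimethyl (1-diazo-2-oxopropyl)phosphonate, K2CO3, MeOH/THF, rt
Reagents that add atoms: dimethyl (1-diazo-2-oxopropyl)phosphonate, CC(=O)C(=[N+]=[N-])P(=O)(OC)OC
Why: Ohira–Bestmann homologation (Horner–Wadsworth–Emmons-type olefination to the diazoalkene, N2 loss, 1,2-shift) turns the aldehyde into the terminal alkyne under mild carbonate conditions that all three ethers tolerate.

Step 4
Reactants: 4 5-(allyloxy)-1,3-bis(benzyloxy)-2-ethynylbenzene
Product: 7 {[4-(allyloxy)-2,6-bis(benzyloxy)phenyl]ethynyloxy}triisopropylsilane, via lithium acetylide 5 (not isolated), via lithium ynolate 6 (not isolated)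
Conditions: n-BuLi (1.0 equiv), THF, −78 °C; t-BuOOLi (from t-BuOOH in decane + LiHMDS, THF, −78 °C), −78 → 0 °C; TIPSOTf, −78 → 0 °C
Reagents that add atoms: n-butyllithium, [Li]CCCC (lithium kept only in 5 and 6); tert-butyl hydroperoxide, CC(C)(C)OO; triisopropylsilyl trifluoromethanesulfonate, CC(C)[Si](OS(=O)(=O)C(F)(F)F)(C(C)C)C(C)C
Why: Oxidation of a lithium acetylide with lithium tert-butyl peroxide gives the ynolate at the open terminal carbon, away from the two ortho benzyloxy groups that would slow a homologation at a benzoate carbonyl, and the bulky silyl triflate traps the ynolate on oxygen.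

Step 5
Reactants: 8 2,3-butanedione
Product: 9 3-(triisopropylsilyloxy)but-3-en-2-one
Conditions: TIPSOTf (1.0 equiv), Et3N, CH2Cl2, 0 °C (8 in slight excess)
Reagents that add atoms: triisopropylsilyl trifluoromethanesulfonate, CC(C)[Si](OS(=O)(=O)C(F)(F)F)(C(C)C)C(C)C
Why: Soft enolisation with silyl triflate and amine O-silylates the 1,2-diketone cleanly, whereas alkyl halides on its enolate would give C-alkylation and aldol products, and one equivalent of triflate stops at the mono enol ether.

Step 6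
Reactants: 9 3-(triisopropylsilyloxy)but-3-en-2-one
Product: 12 1-diazo-3-(triisopropylsilyloxy)but-3-en-2-one, via lithium enolate 10 (not isolated), via trifluoroacetyl diketone 11 (not isolated)
Conditions: LiHMDS, THF, −78 °C; CF3CO2CH2CF3, −78 °C; dilute HCl work-up; then 4-acetamidobenzenesulfonyl azide, Et3N, H2O (1 equiv), MeCN, rt
Reagents that add atoms: lithium hexamethyldisilazide, [Li]N([Si](C)(C)C)[Si](C)(C)C (lithium kept only in 10); 2,2,2-trifluoroethyl trifluoroacetate, O=C(OCC(F)(F)F)C(F)(F)F (kept only in 11); 4-acetamidobenzenesulfonyl azide, CC(=O)Nc1ccc(cc1)S(=O)(=O)N=[N+]=[N-]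
Why: Detrifluoroacetylative diazo transfer (Claisen trifluoroacetylation of the only enolisable methyl group, Regitz transfer, loss of the trifluoroacetyl group) gives the α'-diazo enone without exposing the alkene to diazomethane.

Step 7
Reactants: 7 {[4-(allyloxy)-2,6-bis(benzyloxy)phenyl]ethynyloxy}triisopropylsilane; 12 1-diazo-3-(triisopropylsilyloxy)but-3-en-2-one
Product: 17 4'-(allyloxy)-2',6'-bis(benzyloxy)-4,6-bis(triisopropylsilyloxy)biphenyl-2-ol, via vinylketene 13 (not isolated), via vinylcyclobutenone 14 (not isolated), via dienylketene 15 (not isolated), via cyclohexadienone 16 (not isolated)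
Conditions: 12 (1.5 equiv, added in portions), degassed toluene (0.2 M), hν 365 nm (LED or filtered medium-pressure Hg lamp), 20 °C; then 110 °C
Reagents that add atoms: none
Why: Light absorbed by the long-wave band of 12 expels N2 and the 1-siloxyvinyl group shifts to the former diazo carbon (Wolff rearrangement, forms C6''–C5'') to give vinylketene 13. The ring-A-bearing alkyne carbon of 7, made nucleophilic by the siloxy group, bonds to the ketene carbonyl carbon (C8''–C8a'') and the siloxy carbon to the ketene α-carbon (C7''–C6''), a polarity-matched [2+2] cycloaddition that closes the transient four-membered ring of 14. Strain release opens 14 by 4π electrocyclic cleavage to dienylketene 15, and ring A'' closes by 6π electrocyclisation between the ketene carbon and the terminal CH2 (C4a''–C8a''), after which dienone 16 tautomerises to phenol 17; the final heating carries any surviving 14 through. The closest known reaction is the Danheiser benzannulation of triisopropylsiloxyalkynes with vinylketenes made by photochemical Wolff rearrangement, which is known for α-alkoxyvinyl diazoketones. No lasting stereocentre is formed (C4 of 14 is lost on ring opening) and the new axis is not yet stereogenic because ring A is symmetric about it. The step needs regioselectivity, secured by the ynol ether polarisation that outweighs the aryl group and places the former ketene oxygen (future O1'') beside C8'', and chemoselectivity for the ynol ether over the allyl alkene and the benzyl ethers, secured by the far higher ketenophilicity of the ynol ether and by irradiating where only the diazoketone absorbs.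

Step 8
Reactants: 18 1-(benzyloxy)-4-ethynylbenzene
Product: 20 methyl 3-[4-(benzyloxy)phenyl]prop-2-ynoate, via lithium acetylide 19 (not isolated)
Conditions: n-BuLi, THF, −78 °C; ClCO2Me, −78 °C → rt
Reagents that add atoms: n-butyllithium, [Li]CCCC (lithium kept only in 19); methyl chloroformate, COC(=O)Cl
Why: C-acylation of a lithium acetylide with a chloroformate is the standard route to aryl propiolates, and the benzyl ether is inert at low temperature.

Step 9
Reactants: 17 4'-(allyloxy)-2',6'-bis(benzyloxy)-4,6-bis(triisopropylsilyloxy)biphenyl-2-ol; 20 methyl 3-[4-(benzyloxy)phenyl]prop-2-ynoate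
Product: 21 methyl (Z)-3-[4-(benzyloxy)phenyl]-3-{[4'-(allyloxy)-2',6'-bis(benzyloxy)-4,6-bis(triisopropylsilyloxy)biphenyl-2-yl]oxy}acrylate
Conditions: Cs2CO3 (0.3 equiv), 4 Å MS, MeCN, 50 °C
Reagents that add atoms: none
Why: Base-catalysed oxa-Michael addition of the single free phenol to the aryl propiolate forms O1''–C2'' by anti addition, which places aryloxy and ester groups cis, and substoichiometric carbonate in dry acetonitrile should spare the aryl silyl ethers.

Step 10
Reactants: 21 bis-silyl aryloxyacrylate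
Product: 22 methyl (Z)-3-[4-(benzyloxy)phenyl]-3-{[4'-(allyloxy)-2',4,6,6'-tetrakis(benzyloxy)biphenyl-2-yl]oxy}acrylate
Conditions: CsF, BnBr, DMF, rt → 40 °C
Reagents that add atoms: benzyl bromide, BrCc1ccccc1
Why: Fluoride desilylation with in situ Williamson benzylation exchanges both base-labile aryl silyl ethers (C5''–O and C7''–O) for benzyl ethers before saponification, and the excess halide traps each phenoxide as it forms.

Step 11
Reactants: 22 methyl aryloxyacrylate (all benzyl)
Product: 23 (Z)-3-[4-(benzyloxy)phenyl]-3-{[4'-(allyloxy)-2',4,6,6'-tetrakis(benzyloxy)biphenyl-2-yl]oxy}acrylic acid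
Conditions: LiOH, THF/MeOH/H2O, 40 °C; then cold 1 M HCl to pH 3
Reagents that add atoms: lithium hydroxide, [Li+].[OH-]
Why: Saponification of the methyl ester is faster than conjugate attack on the donor-substituted alkene, and nothing else in the molecule is base-labile.

Step 12
Reactants: 23 aryloxyacrylic acid
Product: 25 8-[4-(allyloxy)-2,6-bis(benzyloxy)phenyl]-5,7-bis(benzyloxy)-2-[4-(benzyloxy)phenyl]-4H-chromen-4-one, via mixed anhydride 24 (not isolated)
Conditions: (CF3CO)2O (1.5 equiv), CH2Cl2, 0 °C → rt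
Reagents that add atoms: trifluoroacetic anhydride, O=C(OC(=O)C(F)(F)F)C(F)(F)F (kept only in 24)
Why: Intramolecular Friedel–Crafts acylation through the acyl trifluoroacetate closes ring C'' at C4a'', the only open position next to O1'' and one activated by three oxygens, and any (E) isomer should equilibrate by reversible α-protonation in the trifluoroacetic acid that forms.

Step 13
Reactants: 25 allyl-protected flavone
Product: 26 5,7-bis(benzyloxy)-8-[2,6-bis(benzyloxy)-4-hydroxyphenyl]-2-[4-(benzyloxy)phenyl]-4H-chromen-4-one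
Conditions: Pd(PPh3)4 (5 mol %), morpholine, THF, rt
Reagents that add atoms: none
Why: Zerovalent palladium ionises the allyl aryl ether to a π-allyl complex and the phenoxide, and morpholine takes up the allyl group (Tsuji–Trost deallylation), leaving benzyl ethers and flavone untouched.

Step 14
Reactants: 27 4'-hydroxyacetophenone
Product: 28 allyl 3-(4-hydroxyphenyl)-3-oxopropanoate
Conditions: NaH (3 equiv), diallyl carbonate, THF, reflux; then 1 M HCl
Reagents that add atoms: diallyl carbonate, C=CCOC(=O)OCC=C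
Why: Crossed Claisen condensation of the ketone enolate with a dialkyl carbonate is driven by deprotonation of the β-keto ester, and any carbonate formed on the phenoxide reverts because phenoxide is the better leaving group.

Step 15
Reactants: 28 allyl 3-(4-hydroxyphenyl)-3-oxopropanoate
Product: 29 allyl 3-{4-[(benzyloxycarbonyl)oxy]phenyl}-3-oxopropanoate
Conditions: CbzCl (1.05 equiv), Et3N, CH2Cl2, 0 °C
Reagents that add atoms: benzyl chloroformate, O=C(Cl)OCc1ccccc1
Why: O-acylation takes the para-acyl phenol, which is more acidic than the β-keto ester, and the carbonate turns the ring oxygen from a strong into a weak donor while remaining hydrogenolysable.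

Step 16
Reactants: 29 allyl 3-{4-[(benzyloxycarbonyl)oxy]phenyl}-3-oxopropanoate
Product: 30 allyl (3R)-3-{4-[(benzyloxycarbonyl)oxy]phenyl}-3-hydroxypropanoate
Conditions: RuCl[(R,R)-TsDPEN](p-cymene) (1 mol %), HCO2H/Et3N 5:2, CH2Cl2, 30 °C; recrystallisation if the enantiopurity needs upgrading
Reagents that add atoms: none
Why: Noyori–Ikariya asymmetric transfer hydrogenation with the (R,R) catalyst delivers hydride to the Si face of the aryl ketone (aryl/arene contact in the six-membered transition state) and sets the (R) carbinol, while allyl ester and carbonate are not reduced.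

Step 17
Reactants: 26 flavone phenol; 30 allyl (3R)-β-hydroxy ester
Product: 31 allyl (3S)-3-{4-[(benzyloxycarbonyl)oxy]phenyl}-3-(3,5-bis(benzyloxy)-4-{5,7-bis(benzyloxy)-2-[4-(benzyloxy)phenyl]-4-oxo-4H-chromen-8-yl}phenoxy)propanoate
Conditions: PPh3, DIAD, toluene, 0 °C → rt (30 1.3 equiv)
Reagents that add atoms: none
Why: Mitsunobu etherification displaces the alkoxyphosphonium group by the unhindered phenoxide of 26 in an SN2 step that inverts (R) to (S), the C2 configuration of the target, and the weakly donating carbonate on the aryl ring disfavours the ionisation that erodes inversion in para-alkoxybenzylic alcohols.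

Step 18
Reactants: 31 allyl (3S)-ester
Product: 32 (3S)-3-{4-[(benzyloxycarbonyl)oxy]phenyl}-3-(3,5-bis(benzyloxy)-4-{5,7-bis(benzyloxy)-2-[4-(benzyloxy)phenyl]-4-oxo-4H-chromen-8-yl}phenoxy)propanoic acid
Conditions: Pd(PPh3)4 (5 mol %), N-methylaniline, THF, rt
Reagents that add atoms: none
Why: Allyl transfer from the ester to a weakly basic amine under zerovalent palladium catalysis frees the acid under near-neutral conditions, so that neither β-elimination of the aryloxy group nor cleavage of the aryl carbonate should occur.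

Step 19
Reactants: 32 (3S)-acid
Product: 34 (2S)-5,7-bis(benzyloxy)-6-{5,7-bis(benzyloxy)-2-[4-(benzyloxy)phenyl]-4-oxo-4H-chromen-8-yl}-2-{4-[(benzyloxycarbonyl)oxy]phenyl}chroman-4-one, via mixed anhydride 33 (not isolated)
Conditions: (CF3CO)2O (1.5 equiv), CH2Cl2, 0 °C
Reagents that add atoms: trifluoroacetic anhydride, O=C(OC(=O)C(F)(F)F)C(F)(F)F (kept only in 33)
Why: Intramolecular Friedel–Crafts acylation through the acyl trifluoroacetate closes ring C on either of the two constitutionally equivalent carbons next to O1 (this choice only fixes the sense of the axis), and C2 is not touched because the carbonate-bearing aryl group does not support ionisation of the C2–O1 bond in dilute trifluoroacetic acid.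

Step 20
Reactants: 34 protected flavanone–flavone
Product: 35 (2S)-5,7-dihydroxy-6-[5,7-dihydroxy-2-(4-hydroxyphenyl)-4-oxo-4H-chromen-8-yl]-2-(4-hydroxyphenyl)chroman-4-one (target)
Conditions: H2 (1 atm), Pd/C, EtOAc/MeOH, rt, stopped at the calculated uptake
Reagents that add atoms: none
Why: Hydrogenolysis removes the five benzyl ethers and the benzyl carbonate (with loss of CO2) under neutral conditions, which avoids the base-induced ring opening that racemises flavanones and normally leaves the flavone alkene and both carbonyl groups intact.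

**Compound list**

1 | 2,4,6-trihydroxybenzaldehyde | O=Cc1c(O)cc(O)cc1O | starting material
2 | 4-(allyloxy)-2,6-dihydroxybenzaldehyde | C=CCOc1cc(O)c(C=O)c(O)c1 | intermediate
3 | 4-(allyloxy)-2,6-bis(benzyloxy)benzaldehyde | C=CCOc1cc(OCc2ccccc2)c(C=O)c(OCc2ccccc2)c1 | intermediate
4 | 5-(allyloxy)-1,3-bis(benzyloxy)-2-ethynylbenzene | C#Cc1c(OCc2ccccc2)cc(OCC=C)cc1OCc1ccccc1 | intermediate
5 | lithium acetylide of 4 (not isolated) | [Li]C#Cc1c(OCc2ccccc2)cc(OCC=C)cc1OCc1ccccc1 | intermediate
6 | lithium 2-arylethynolate (not isolated) | [Li]OC#Cc1c(OCc2ccccc2)cc(OCC=C)cc1OCc1ccccc1 | intermediate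
7 | {[4-(allyloxy)-2,6-bis(benzyloxy)phenyl]ethynyloxy}triisopropylsilane | CC(C)[Si](OC#Cc1c(OCc2ccccc2)cc(OCC=C)cc1OCc1ccccc1)(C(C)C)C(C)C | intermediate
8 | 2,3-butanedione | CC(=O)C(C)=O | starting material
9 | 3-(triisopropylsilyloxy)but-3-en-2-one | C=C(O[Si](C(C)C)(C(C)C)C(C)C)C(C)=O | intermediate
10 | lithium enolate of 9 (not isolated) | C=C(O[Li])C(=C)O[Si](C(C)C)(C(C)C)C(C)C | intermediate
11 | 1,1,1-trifluoro-5-(triisopropylsilyloxy)hex-5-ene-2,4-dione (not isolated) | C=C(O[Si](C(C)C)(C(C)C)C(C)C)C(=O)CC(=O)C(F)(F)F | intermediate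
12 | 1-diazo-3-(triisopropylsilyloxy)but-3-en-2-one | C=C(O[Si](C(C)C)(C(C)C)C(C)C)C(=O)C=[N+]=[N-] | intermediate
13 | 3-(triisopropylsilyloxy)buta-1,3-dien-1-one, vinylketene (not isolated) | C=C(O[Si](C(C)C)(C(C)C)C(C)C)C=C=O | intermediate
14 | 2-[4-(allyloxy)-2,6-bis(benzyloxy)phenyl]-3-(triisopropylsilyloxy)-4-[1-(triisopropylsilyloxy)vinyl]cyclobut-2-en-1-one (racemic, not isolated) | O=C1C(c2c(OCc3ccccc3)cc(OCC=C)cc2OCc2ccccc2)=C(O[Si](C(C)C)(C(C)C)C(C)C)C1C(=C)O[Si](C(C)C)(C(C)C)C(C)C | intermediate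
15 | 2-[4-(allyloxy)-2,6-bis(benzyloxy)phenyl]-3,5-bis(triisopropylsilyloxy)hexa-1,3,5-trien-1-one, ketene and vinyl groups cis (not isolated) | O=C=C(c1c(OCc2ccccc2)cc(OCC=C)cc1OCc1ccccc1)/C(O[Si](C(C)C)(C(C)C)C(C)C)=C\C(=C)O[Si](C(C)C)(C(C)C)C(C)C | intermediate
16 | 2-[4-(allyloxy)-2,6-bis(benzyloxy)phenyl]-3,5-bis(triisopropylsilyloxy)cyclohexa-2,4-dien-1-one (not isolated) | O=C1CC(O[Si](C(C)C)(C(C)C)C(C)C)=CC(O[Si](C(C)C)(C(C)C)C(C)C)=C1c1c(OCc2ccccc2)cc(OCC=C)cc1OCc1ccccc1 | intermediate
17 | 4'-(allyloxy)-2',6'-bis(benzyloxy)-4,6-bis(triisopropylsilyloxy)biphenyl-2-ol | Oc1cc(O[Si](C(C)C)(C(C)C)C(C)C)cc(O[Si](C(C)C)(C(C)C)C(C)C)c1-c1c(OCc2ccccc2)cc(OCC=C)cc1OCc1ccccc1 | intermediate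
18 | 1-(benzyloxy)-4-ethynylbenzene | C#Cc1ccc(OCc2ccccc2)cc1 | starting material
19 | lithium acetylide of 18 (not isolated) | [Li]C#Cc1ccc(OCc2ccccc2)cc1 | intermediate
20 | methyl 3-[4-(benzyloxy)phenyl]prop-2-ynoate | COC(=O)C#Cc1ccc(OCc2ccccc2)cc1 | intermediate
21 | methyl (Z)-3-[4-(benzyloxy)phenyl]-3-{[4'-(allyloxy)-2',6'-bis(benzyloxy)-4,6-bis(triisopropylsilyloxy)biphenyl-2-yl]oxy}acrylate | COC(=O)/C=C(\Oc1cc(O[Si](C(C)C)(C(C)C)C(C)C)cc(O[Si](C(C)C)(C(C)C)C(C)C)c1-c1c(OCc2ccccc2)cc(OCC=C)cc1OCc1ccccc1)c1ccc(OCc2ccccc2)cc1 | intermediate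
22 | methyl (Z)-3-[4-(benzyloxy)phenyl]-3-{[4'-(allyloxy)-2',4,6,6'-tetrakis(benzyloxy)biphenyl-2-yl]oxy}acrylate | COC(=O)/C=C(\Oc1cc(OCc2ccccc2)cc(OCc2ccccc2)c1-c1c(OCc2ccccc2)cc(OCC=C)cc1OCc1ccccc1)c1ccc(OCc2ccccc2)cc1 | intermediate
23 | (Z)-3-[4-(benzyloxy)phenyl]-3-{[4'-(allyloxy)-2',4,6,6'-tetrakis(benzyloxy)biphenyl-2-yl]oxy}acrylic acid | OC(=O)/C=C(\Oc1cc(OCc2ccccc2)cc(OCc2ccccc2)c1-c1c(OCc2ccccc2)cc(OCC=C)cc1OCc1ccccc1)c1ccc(OCc2ccccc2)cc1 | intermediate
24 | mixed trifluoroacetic anhydride of 23 (not isolated) | O=C(OC(=O)C(F)(F)F)/C=C(\Oc1cc(OCc2ccccc2)cc(OCc2ccccc2)c1-c1c(OCc2ccccc2)cc(OCC=C)cc1OCc1ccccc1)c1ccc(OCc2ccccc2)cc1 | intermediate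
25 | 8-[4-(allyloxy)-2,6-bis(benzyloxy)phenyl]-5,7-bis(benzyloxy)-2-[4-(benzyloxy)phenyl]-4H-chromen-4-one | O=c1cc(-c2ccc(OCc3ccccc3)cc2)oc2c(-c3c(OCc4ccccc4)cc(OCC=C)cc3OCc3ccccc3)c(OCc3ccccc3)cc(OCc3ccccc3)c12 | intermediate
26 | 5,7-bis(benzyloxy)-8-[2,6-bis(benzyloxy)-4-hydroxyphenyl]-2-[4-(benzyloxy)phenyl]-4H-chromen-4-one | O=c1cc(-c2ccc(OCc3ccccc3)cc2)oc2c(-c3c(OCc4ccccc4)cc(O)cc3OCc3ccccc3)c(OCc3ccccc3)cc(OCc3ccccc3)c12 | intermediate
27 | 4'-hydroxyacetophenone | CC(=O)c1ccc(O)cc1 | starting material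
28 | allyl 3-(4-hydroxyphenyl)-3-oxopropanoate | C=CCOC(=O)CC(=O)c1ccc(O)cc1 | intermediate
29 | allyl 3-{4-[(benzyloxycarbonyl)oxy]phenyl}-3-oxopropanoate | C=CCOC(=O)CC(=O)c1ccc(OC(=O)OCc2ccccc2)cc1 | intermediate
30 | allyl (3R)-3-{4-[(benzyloxycarbonyl)oxy]phenyl}-3-hydroxypropanoate | C=CCOC(=O)C[C@@H](O)c1ccc(OC(=O)OCc2ccccc2)cc1 | intermediate
31 | allyl (3S)-3-aryl-3-aryloxypropanoate from 26 and 30 | C=CCOC(=O)C[C@H](Oc1cc(OCc2ccccc2)c(-c2c(OCc3ccccc3)cc(OCc3ccccc3)c3c(=O)cc(-c4ccc(OCc5ccccc5)cc4)oc23)c(OCc2ccccc2)c1)c1ccc(OC(=O)OCc2ccccc2)cc1 | intermediate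
32 | (3S)-3-aryl-3-aryloxypropanoic acid from 31 | OC(=O)C[C@H](Oc1cc(OCc2ccccc2)c(-c2c(OCc3ccccc3)cc(OCc3ccccc3)c3c(=O)cc(-c4ccc(OCc5ccccc5)cc4)oc23)c(OCc2ccccc2)c1)c1ccc(OC(=O)OCc2ccccc2)cc1 | intermediate
33 | mixed trifluoroacetic anhydride of 32 (not isolated) | O=C(C[C@H](Oc1cc(OCc2ccccc2)c(-c2c(OCc3ccccc3)cc(OCc3ccccc3)c3c(=O)cc(-c4ccc(OCc5ccccc5)cc4)oc23)c(OCc2ccccc2)c1)c1ccc(OC(=O)OCc2ccccc2)cc1)OC(=O)C(F)(F)F | intermediate
34 | (2S)-5,7-bis(benzyloxy)-6-{5,7-bis(benzyloxy)-2-[4-(benzyloxy)phenyl]-4-oxo-4H-chromen-8-yl}-2-{4-[(benzyloxycarbonyl)oxy]phenyl}chroman-4-one | O=C1C[C@@H](c2ccc(OC(=O)OCc3ccccc3)cc2)Oc2cc(OCc3ccccc3)c(-c3c(OCc4ccccc4)cc(OCc4ccccc4)c4c(=O)cc(-c5ccc(OCc6ccccc6)cc5)oc34)c(OCc3ccccc3)c21 | intermediate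
35 | (2S)-5,7-dihydroxy-6-[5,7-dihydroxy-2-(4-hydroxyphenyl)-4-oxo-4H-chromen-8-yl]-2-(4-hydroxyphenyl)chroman-4-one (CNP0154104.1) | O=C1C[C@@H](c2ccc(O)cc2)Oc2cc(O)c(-c3c(O)cc(O)c4c(=O)cc(-c5ccc(O)cc5)oc34)c(O)c21 | target

**Step count and risks**

Total step count: 20. Longest linear sequence: 14 steps (1–4, 7, 9–13, 17–20).

Steps most likely to fail:

Step 7. The vinylketene may form faster than the ynol ether, shielded by two ortho benzyloxy groups, can capture it, and would then be lost to dimerisation. Alternatively, part of the light may be taken up by the electron-rich aryl alkyne, which would degrade photochemically. The fallback sets out from 7 and comes back at 17, and uses neither light nor a diazo compound. Cyclobutane-1,3-dione is O-silylated (TIPSOTf, Et3N, CH2Cl2, 0 °C) to 3-(triisopropylsilyloxy)cyclobut-2-en-1-one F1. Heating F1 with 7 in toluene in a sealed tube at about 130 °C opens the four-membered ring thermally and slowly to the same vinylketene 13. Its stationary concentration stays low, and the cascade through 14, 15 and 16 should end at 17. This is the thermal cyclobutenone version of the Danheiser benzannulation.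

Step 17. The alkoxyphosphonium salt of the β-hydroxy ester may undergo β-elimination to the cinnamate, or partial ionisation that lowers the fidelity of inversion. The fallback sets out from 26 and comes back at 35, and sets C2 by catalyst control instead of substitution.
- Ring A of 26 is C-acetylated next to the free hydroxyl (AcOH, (CF3CO)2O, CH2Cl2, then K2CO3/MeOH to remove O-acyl groups) to give the ortho-hydroxyacetophenone F6.
- Heating with DMF dimethyl acetal gives the enaminone F7.
- HCl in CH2Cl2 closes it to the chromone F8.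
- Asymmetric 1,4-addition of 4-(benzyloxy)phenylboronic acid follows, with [Rh(OH)(cod)]2 and an electron-poor chiral biaryl bisphosphine in toluene/H2O, the ligand antipode being chosen for the (S) product. The 2-aryl-substituted flavone enone is too hindered to react. This gives the hexabenzyl flavanone F9.
- Hydrogenolysis as in step 20 gives 35.

Step 9. The conjugate addition may stall, because the phenoxide sits beside the twisted ring A and the acceptor is deactivated by its para-alkoxyaryl group. Forcing it may cause base-induced silyl loss or silyl transfer, which would set further phenoxides free to add as well. The fallback sets out from 17 and comes back at 25, and also bypasses steps 10–12.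
- Ortho-formylation with MgCl2, Et3N and paraformaldehyde (Casnati–Skattebøl; only C4a'' is open next to the hydroxyl) gives the salicylaldehyde F2.
- Two equivalents of lithium acetylide 19 add to give the propargylic alcohol F3.
- MnO2 oxidises it to the ynone F4.
- Diethylamine in ethanol brings about 6-endo closure by way of the enaminone to the bis-silylated flavone F5.
- CsF and BnBr as in step 10 give 25.

**Further compounds**

F1 | step 7 | 3-(triisopropylsilyloxy)cyclobut-2-en-1-one | O=C1C=C(O[Si](C(C)C)(C(C)C)C(C)C)C1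
F2 | step 9 | 3-[4-(allyloxy)-2,6-bis(benzyloxy)phenyl]-2-hydroxy-4,6-bis(triisopropylsilyloxy)benzaldehyde | O=Cc1c(O)c(-c2c(OCc3ccccc3)cc(OCC=C)cc2OCc2ccccc2)c(O[Si](C(C)C)(C(C)C)C(C)C)cc1O[Si](C(C)C)(C(C)C)C(C)C
F3 | step 9 | racemic 1-aryl-3-[4-(benzyloxy)phenyl]prop-2-yn-1-ol from F2 and 19 | OC(C#Cc1ccc(OCc2ccccc2)cc1)c1c(O)c(-c2c(OCc3ccccc3)cc(OCC=C)cc2OCc2ccccc2)c(O[Si](C(C)C)(C(C)C)C(C)C)cc1O[Si](C(C)C)(C(C)C)C(C)C
F4 | step 9 | 1-aryl-3-[4-(benzyloxy)phenyl]prop-2-yn-1-one from F3 | O=C(C#Cc1ccc(OCc2ccccc2)cc1)c1c(O)c(-c2c(OCc3ccccc3)cc(OCC=C)cc2OCc2ccccc2)c(O[Si](C(C)C)(C(C)C)C(C)C)cc1O[Si](C(C)C)(C(C)C)C(C)C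
F5 | step 9 | 8-[4-(allyloxy)-2,6-bis(benzyloxy)phenyl]-2-[4-(benzyloxy)phenyl]-5,7-bis(triisopropylsilyloxy)-4H-chromen-4-one | O=c1cc(-c2ccc(OCc3ccccc3)cc2)oc2c(-c3c(OCc4ccccc4)cc(OCC=C)cc3OCc3ccccc3)c(O[Si](C(C)C)(C(C)C)C(C)C)cc(O[Si](C(C)C)(C(C)C)C(C)C)c12
F6 | step 17 | 8-[3-acetyl-2,6-bis(benzyloxy)-4-hydroxyphenyl]-5,7-bis(benzyloxy)-2-[4-(benzyloxy)phenyl]-4H-chromen-4-one | CC(=O)c1c(O)cc(OCc2ccccc2)c(-c2c(OCc3ccccc3)cc(OCc3ccccc3)c3c(=O)cc(-c4ccc(OCc5ccccc5)cc4)oc23)c1OCc1ccccc1
F7 | step 17 | (E)-3-(dimethylamino)acryloyl analogue of F6 (enaminone) | CN(C)/C=C/C(=O)c1c(O)cc(OCc2ccccc2)c(-c2c(OCc3ccccc3)cc(OCc3ccccc3)c3c(=O)cc(-c4ccc(OCc5ccccc5)cc4)oc23)c1OCc1ccccc1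
F8 | step 17 | 5,7-bis(benzyloxy)-6-{5,7-bis(benzyloxy)-2-[4-(benzyloxy)phenyl]-4-oxo-4H-chromen-8-yl}-4H-chromen-4-one | O=c1ccoc2cc(OCc3ccccc3)c(-c3c(OCc4ccccc4)cc(OCc4ccccc4)c4c(=O)cc(-c5ccc(OCc6ccccc6)cc5)oc34)c(OCc3ccccc3)c12
F9 | step 17 | (2S)-5,7-bis(benzyloxy)-2-[4-(benzyloxy)phenyl]-6-{5,7-bis(benzyloxy)-2-[4-(benzyloxy)phenyl]-4-oxo-4H-chromen-8-yl}chroman-4-one | O=C1C[C@@H](c2ccc(OCc3ccccc3)cc2)Oc2cc(OCc3ccccc3)c(-c3c(OCc4ccccc4)cc(OCc4ccccc4)c4c(=O)cc(-c5ccc(OCc6ccccc6)cc5)oc34)c(OCc3ccccc3)c21
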